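## Retrosynthetic overview (disconnections listed in the order the bonds are made)

1. Chain numbering: C1 = OCH2, C20 = stereocentre. C16–C17 and C16–C18: 16-hexadecanolide 1 (C1–C16) + EtMgBr (C17, C18) → cyclopropanol 2 (Kulinkovich). This cyclopropane is the only ring formed in the route and is opened again in the next step; the arene is bought.
2. Key disconnection C18–C19: 2 reacts as a ketone homoenolate (C18, β to the C16 carbonyl, is the nucleophile) with chiral-pool (S)-1-iodo-2-methylbutane 3 (C19–C22, methyl branch, S centre already present) → ketone 4.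
3. The C16 carbonyl is a traceless handle: 4 → hydrazone 5 → (S)-20-methyldocosan-1-ol 6 (Wolff–Kishner).
4. Ester C–O bond: 6 + unprotected 2,3-dihydroxybenzoic acid 7 → (via 8) Gentiside B 9 (Mitsunobu).

Assumption: 1 (fragrance-grade macrolide) and 3 (≥98% ee) are bought as such; the target centre is S and has the same spatial arrangement as the centre of 3.

## Route

Step 1
Reactants: 1 16-hexadecanolide (oxacycloheptadecan-2-one)
Product: 2 1-(15-hydroxypentadecyl)cyclopropan-1-ol
Conditions: EtMgBr (2.8 equiv, slow addition), Ti(OiPr)4 (0.3 equiv), THF, 0 °C → rt; then H2O, 0 °C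
Reagents that add atoms: ethylmagnesium bromide, CC[Mg]Br
Why: Kulinkovich cyclopropanation, in which the titanacyclopropane (iPrO)2Ti(CH2CH2) formed from EtMgBr and catalytic Ti(OiPr)4 adds twice to the ester carbonyl of 1 as a 1,2-dicarbanion, the 17-membered lactone behaving like an open-chain ester, and no stereocentre is created.

Step 2
Reactants: 2 1-(15-hydroxypentadecyl)cyclopropan-1-ol; 3 (S)-1-iodo-2-methylbutane
Product: 4 (S)-22-hydroxy-3-methyldocosan-7-one (1-hydroxy-20-methyldocosan-16-one in target numbering)
Conditions: 3 (1.5 equiv), Ni(cod)2 (10 mol %), 4,4',4''-tri-tert-butyl-2,2':6',2''-terpyridine (12 mol %), Cs2CO3 (1.5 equiv), DMA, 25 → 40 °C, Ar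
Reagents that add atoms: none
Why: Proposed new method: the nickel alkoxide of the strained cyclopropanol undergoes β-carbon elimination to a β-nickelated ketone (a ketone homoenolate, nucleophilic at C18), the monovalent alkylnickel abstracts iodine from 3 to give the primary 2-methylbutyl radical, and radical capture followed by C(sp3)–C(sp3) reductive elimination from trivalent nickel forms C18–C19, the closest known reaction types being the nickel-catalysed β-alkylation of cyclopropanol-derived homoenolates with redox-active N-acyloxyphthalimides and the nickel/terpyridine alkyl–alkyl Negishi coupling of unactivated primary iodides; the stereocentre of 3 is β to the reacting carbon, is never a radical or carbanion site and is carried through unchanged.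

Step 3
Reactants: 4 (S)-22-hydroxy-3-methyldocosan-7-one
Product: 6 (S)-20-methyldocosan-1-ol, via ketone hydrazone 5 (not isolated)
Conditions: N2H4·H2O (6 equiv), KOH (4 equiv), diethylene glycol, 130 °C, 2 h; then distil off H2O/N2H4, 200 °C, 4 h
Reagents that add atoms: none
Why: Wolff–Kishner reduction (Huang–Minlon procedure), in which hydrazone 5 loses N2 under hot KOH to leave a methylene, the primary alcohol is inert and the stereocentre, four carbons from the carbonyl, cannot epimerise.

Step 4
Reactants: 6 (S)-20-methyldocosan-1-ol; 7 2,3-dihydroxybenzoic acid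
Product: 9 Gentiside B [(S)-20-methyldocosyl 2,3-dihydroxybenzoate], via alkoxyphosphonium carboxylate 8 (not isolated)
Conditions: 7 (1.3 equiv), PPh3 (1.3 equiv), DIAD (1.3 equiv, added last), THF, 0 °C → rt
Reagents that add atoms: none
Why: Mitsunobu esterification, in which only the carboxylic acid (pKa about 3) protonates the PPh3/DIAD betaine, so the carboxylate displaces Ph3P=O from the primary alkoxyphosphonium 8 by SN2 while the phenols (pKa about 10, the 2-OH hydrogen-bonded to the carbonyl) stay free, and no stereocentre is involved.

## Compound list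

1 | 16-hexadecanolide (oxacycloheptadecan-2-one) | O=C1CCCCCCCCCCCCCCCO1 | starting material
2 | 1-(15-hydroxypentadecyl)cyclopropan-1-ol | OCCCCCCCCCCCCCCCC1(O)CC1 | intermediate
3 | (S)-1-iodo-2-methylbutane | CC[C@H](C)CI | starting material
4 | (S)-22-hydroxy-3-methyldocosan-7-one | CC[C@H](C)CCCC(=O)CCCCCCCCCCCCCCCO | intermediate
5 | (S)-16-hydrazinylidene-20-methyldocosan-1-ol (hydrazone of 4) | CC[C@H](C)CCCC(=NN)CCCCCCCCCCCCCCCO | intermediate
6 | (S)-20-methyldocosan-1-ol | CC[C@H](C)CCCCCCCCCCCCCCCCCCCO | intermediate
7 | 2,3-dihydroxybenzoic acid | OC(=O)c1cccc(O)c1O | starting material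
8 | {[(S)-20-methyldocosyl]oxy}triphenylphosphonium 2,3-dihydroxybenzoate | CC[C@H](C)CCCCCCCCCCCCCCCCCCCO[P+](c1ccccc1)(c1ccccc1)c1ccccc1.[O-]C(=O)c1cccc(O)c1O | intermediate
9 | Gentiside B, (S)-20-methyldocosyl 2,3-dihydroxybenzoate | CC[C@H](C)CCCCCCCCCCCCCCCCCCCOC(=O)c1cccc(O)c1O | target

## Step count and risk

Total steps: 4. Longest linear sequence: 4 (1 → 2 → 4 → 6 → 9).

Steps most likely to fail:

Step 2 (highest risk). The direct nickel-homoenolate coupling with an unactivated, β-branched alkyl iodide is unprecedented. It may give the protonated homoenolate (ethyl ketone), the vinyl ketone from β-hydride elimination, or homocoupled iodide. The fallback sets out from 3 and comes back at 4; it keeps the homoenolate but changes the alkyl partner to a decarboxylative radical precursor, for which the nickel-catalysed β-alkylation of cyclopropanols is established. Iodide 3 is converted with Mg turnings in THF into (S)-(2-methylbutyl)magnesium iodide F1 (the β-stereocentre is configurationally safe). Carboxylation with CO2 and HCl work-up gives (S)-3-methylpentanoic acid F2. Esterification with N-hydroxyphthalimide (DIC, catalytic DMAP, CH2Cl2) gives 1,3-dioxoisoindolin-2-yl (S)-3-methylpentanoate F3. F3 and cyclopropanol 2 are then coupled with NiCl2·glyme and a bipyridine ligand in DMA, with loss of CO2 and phthalimide, to give ketone 4, and the route resumes at step 3.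

Step 1. On the macrolactone, the ω-alkoxide released on ring opening, together with the titanium alkoxide, can transesterify unreacted 1 to oligomers, and double ethyl addition can compete. The fallback sets out from 1 and comes back at 2, building the cyclopropanol by carbenoid cyclopropanation of an enol ether instead. MeLi (1.05 equiv, THF, −78 °C) opens 1 to 17-hydroxyheptadecan-2-one F4. LiN(iPr)2 (2.2 equiv) and Me3SiCl at −78 °C give the kinetic, terminal enol ether 2,17-bis(trimethylsilyloxy)heptadec-1-ene F5. Simmons–Smith cyclopropanation (Et2Zn, CH2I2, CH2Cl2, 0 °C) gives 1-(trimethylsilyloxy)-1-[15-(trimethylsilyloxy)pentadecyl]cyclopropane F6. K2CO3 in MeOH removes both silyl groups to give 2.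

Step 4. With the catechol unprotected, the Mitsunobu reagents may O-alkylate a phenol or tie up the catechol as a phosphorane. The fallback sets out from 6 and comes back at 9, replacing in-situ alcohol activation by an isolated electrophile and a base too weak to deprotonate phenols. Appel bromination (CBr4, PPh3, CH2Cl2, 0 °C) gives (S)-1-bromo-20-methyldocosane F7. F7 alkylates the carboxylate of 7 (KHCO3, DMF, 60 °C) to give 9.

## Further compounds

F1 | step 2 | (S)-(2-methylbutyl)magnesium iodide | CC[C@H](C)C[Mg]I
F2 | step 2 | (S)-3-methylpentanoic acid | CC[C@H](C)CC(=O)O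
F3 | step 2 | 1,3-dioxoisoindolin-2-yl (S)-3-methylpentanoate | CC[C@H](C)CC(=O)ON1C(=O)c2ccccc2C1=O
F4 | step 1 | 17-hydroxyheptadecan-2-one | CC(=O)CCCCCCCCCCCCCCCO
F5 | step 1 | 2,17-bis(trimethylsilyloxy)heptadec-1-ene | C=C(O[Si](C)(C)C)CCCCCCCCCCCCCCCO[Si](C)(C)C
F6 | step 1 | 1-(trimethylsilyloxy)-1-[15-(trimethylsilyloxy)pentadecyl]cyclopropane | C[Si](C)(C)OC1(CC1)CCCCCCCCCCCCCCCO[Si](C)(C)C
F7 | step 4 | (S)-1-bromo-20-methyldocosane | CC[C@H](C)CCCCCCCCCCCCCCCCCCCBr
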